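The data stem from a simulated flask for an exercise, and the scatter is random.

Count in shares of the substrate charge per minute, and take logarithms of the rates. In each flask the substrate goes to target with the first nucleophile while the gas is held.

| flask | substrate | first nucleophile | gas | temperature | remark | time |
|---|---|---|---|---|---|---|
| green | 0.065 M | 1.3 equiv | 11 mM (held) | 20 °C | run made earlier |  |
| violet | 0.091 M | 1.3 equiv | 11 mM (held) | 31 °C | run made earlier |  |
| grey | 0.14 M | 1.3 equiv | 11 mM (held) | 20 °C | run made earlier |  |
| Tuesday's | 0.065 M | 1.30 equiv (fed, over 40 s) | 11 mM (held) | 25 °C | all else is in the flask from the start; the feed brings no volume worth counting | 3.0 min |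
| Friday's | 0.065 M | 1.30 equiv (fed, over 40 s) | 11 mM (held) |  | the addition at −5 °C, then warmed to 25 °C; the feed brings no volume worth counting | 3.0 min |
| Wednesday's | 0.065 M (fed, over 4.0 s) | 1.30 equiv | 11 mM (held) | 25 °C | all else is in the flask from the start; the feed brings no volume worth counting | 3.0 min |
| Saturday's | 0.065 M (fed, over 40 s) | 1.30 equiv | 11 mM (held) | 25 °C | all else is in the flask from the start; the feed brings no volume worth counting | 3.0 min |

| green: time / min | green: target / % | violet: time / min | violet: target / % | grey: time / min | grey: target / % |
|---|---|---|---|---|---|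
| 0.417 | 10.2 | 0.250 | 19.1 | 0.833 | 19.7 |
| 1.00 | 21.1 | 0.667 | 39.8 | 2.00 | 38.2 |
| 2.00 | 31.7 | 1.50 | 59.2 | 2.50 | 44.4 |
| 3.00 | 40.6 | 4.00 | 68.2 | 4.00 | 55.0 |

(scatter of a reading: 0.5 percentage points)

- at the start none of the gas is in solution

- which flask leads in amount of target, in percent of the substrate charged ("all alike" within 1.5 percentage points) (Tuesday's / Friday's / Wednesday's / Saturday's / all alike)
- how much target is there at the end, in percent of the substrate charged: Tuesday's
- how much target is there at the end, in percent of the substrate charged: Friday's
- how much target is there at the end, in percent of the substrate charged: Wednesday's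
- how much target is there at the end, in percent of the substrate charged: Saturday's

Start with green: its first reading gives 0.245 min⁻¹. Grey, at twice the charge, gives 0.236 min⁻¹, about the same, the mark of a first-order loss, so keep the rate as a share. Green's last interval gives 0.0890 min⁻¹, which is 0.440 of a power of ten lower across 2.29 min.

Now heat it. Violet's first reading, 0.764 min⁻¹, interpolated on the logarithm, raises green's rate by 1.68 at 25 °C, so the start rate r is 0.410 min⁻¹. Assume the fall quickens by the same factor. Then the target rate needs 3.11 min to drop by one power of ten; call this the decade time D.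

Summed over unlimited time, such a rate gives a reckoned total C, which is r times D over the natural logarithm of ten: 55.4%. After a running time t, the target is C minus C lowered by t/D powers of ten.

Tuesday's substrate is in from the start, so its clock runs in full: 49.4%. Wednesday's loses half of its short feed and comes level at 49.3%. Saturday's loses half of its long feed: 47.7%. At −5 °C the same logarithmic step puts the rate at 0.0184 min⁻¹, far below r, so count Friday's feed as lost time: 45.6%.

The forecast, holding Wednesday's to be “nearly batch, with full nucleophile during the gas-poor start”, gives 53%, against 50% for Tuesday's, 49% for Saturday's and 45% for Friday's, and so parts from this reckoning by setting Wednesday's ahead of Tuesday's.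

The flasks give 51.3% for Wednesday's, 49.6% for Tuesday's, 48.1% for Saturday's and 45.1% for Friday's.

    target ⇌ isomer of the product (K = 0.160, k = 0.00190 s⁻¹, Ea = 88.0 kJ mol⁻¹, ΔH = −11.0 kJ mol⁻¹)
    gas ⇌ second nucleophile, rate k2*(csat - [second nucleophile]) (kL = 0.0310 s⁻¹)
    first nucleophile + intermediate → target (k = 11.0 M⁻¹ s⁻¹, Ea = 37.0 kJ mol⁻¹)
    2 second nucleophile → homo dimer (k = 0.310 M⁻¹ s⁻¹, Ea = 49.0 kJ mol⁻¹)
    substrate → intermediate (k = 0.00920 s⁻¹, Ea = 76.0 kJ mol⁻¹)
    second nucleophile + intermediate → other capture product (k = 51.0 M⁻¹ s⁻¹, Ea = 40.0 kJ mol⁻¹)
    (constants at 25 °C)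

The largest single effect on Wednesday's target is the turning of second nucleophile + intermediate into other capture product: without that step, Wednesday's gives 72.0% in place of 51.3%. With D at 3.11 min, Friday's warm stretch to 3.0 min covers 0.750 of a power of ten. Left until 8.0 min, the same flask covers 2.36, which reckons to 55.2%, and it stands at 55.3%.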